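**Retrosynthetic overview**
1. Lehualide A ⇒ cut the pyranone‑CH2–CH= bond (C1′–C2′): unprotected 4‑hydroxy‑3‑methoxy‑5,6‑dimethyl‑2‑pyranone + a (1E,5Z,8E)‑alkenyl iodide, joined by a new Pd‑catalysed vinylogous alkenylation of the pyranone O,C‑dianion.
2. Alkenyl iodide ⇒ terminal enyne by Zr‑catalysed methylalumination/iodination (sets 2′E); enyne ⇒ (Z)‑allylic bromide + lithiated TMS‑propyne.
3. (2Z,5E)‑skipped dienol ⇒ but‑2‑yn‑1‑ol + (E)‑allylic bromide by trans‑hydroalumination/Cu allylation (sets 6′Z); that bromide ⇒ phenylacetaldehyde by E‑selective Wittig (sets 9′E).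
4. Rings: only the 2‑pyranone is built (Step 3, lactonisation of a triketide made from methyl methoxyacetate, propionyl chloride and an acetyl Weinreb amide), before fragment union; the phenyl ring is bought.

Assumption: the target has no stereogenic centre (it is achiral), so "single enantiomer" is read as the single geometric isomer 2′E,6′Z,9′E (side‑chain carbons primed, counted from the pyranone).

**Step 1**
Reactants: 1 methyl methoxyacetate; 2 propionyl chloride
Product: 3 methyl 2‑methoxy‑3‑oxopentanoate (racemic, labile centre)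
Conditions: 1 (2.1 equiv), LiHMDS (2.1 equiv), THF, −78 °C; then 2 (1.0 equiv), −78 → −20 °C; aq. NH4Cl
Reagents that add atoms: none
Why: Crossed Claisen C‑acylation of a lithium ester enolate by an acid chloride; the second equivalent of enolate deprotonates the more acidic β‑keto ester product and stops over‑acylation.

**Step 2**
Reactants: 3 methyl 2‑methoxy‑3‑oxopentanoate; 4 N‑methoxy‑N‑methylacetamide
Product: 5 methyl 2‑methoxy‑4‑methyl‑3,5‑dioxohexanoate (diastereomer/enol mixture; both centres are erased in Step 3)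
Conditions: LDA (2.2 equiv), THF, −78 → 0 °C; then 4 (1.1 equiv), −78 → 0 °C; 1 M HCl
Reagents that add atoms: none
Why: The β‑keto ester dianion (Weiler type) reacts at its γ‑carbon, and the Weinreb amide gives a stable chelated tetrahedral intermediate, so mono‑acylation to the triketide results.

**Step 3**
Reactants: 5 methyl 2‑methoxy‑4‑methyl‑3,5‑dioxohexanoate
Product: 6 4‑hydroxy‑3‑methoxy‑5,6‑dimethyl‑2H‑pyran‑2‑one
Conditions: DBU (1.5 equiv), toluene, 60 °C; 1 M HCl work‑up
Reagents that add atoms: none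
Why: Base‑mediated enol lactonisation of a 3,5‑dioxo ester (C5 enol oxygen attacks the ester, loss of MeOH), the standard 4‑hydroxy‑2‑pyranone ring closure.

**Step 4**
Reactants: 7 phenylacetaldehyde; 8 ethyl 2‑(triphenylphosphoranylidene)propanoate
Product: 9 ethyl (2E)‑2‑methyl‑4‑phenylbut‑2‑enoate
Conditions: CH2Cl2, 0 °C → rt
Reagents that add atoms: none
Why: Wittig olefination with a stabilised α‑methyl ylide is E‑selective (typically >95:5) and sets the 9′E alkene; neutral conditions avoid isomerisation towards the styrene.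

**Step 5**
Reactants: 9 ethyl (2E)‑2‑methyl‑4‑phenylbut‑2‑enoate
Product: 10 (2E)‑2‑methyl‑4‑phenylbut‑2‑en‑1‑ol
Conditions: DIBAL‑H (2.2 equiv), CH2Cl2, −78 °C; Rochelle salt
Reagents that add atoms: none
Why: 1,2‑Reduction of the enoate to the allylic alcohol by DIBAL‑H leaves the alkene geometry untouched.

**Step 6**
Reactants: 10 (2E)‑2‑methyl‑4‑phenylbut‑2‑en‑1‑ol
Product: 11 [(2E)‑4‑bromo‑3‑methylbut‑2‑en‑1‑yl]benzene
Conditions: CBr4, PPh3, CH2Cl2, 0 °C
Reagents that add atoms: carbon tetrabromide, BrC(Br)(Br)Br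
Why: Appel bromination is an SN2 displacement at the primary carbinol carbon, with no allylic transposition or E/Z erosion at 0 °C.

**Step 7**
Reactants: 12 but‑2‑yn‑1‑ol; 11 [(2E)‑4‑bromo‑3‑methylbut‑2‑en‑1‑yl]benzene
Product: 13 (2Z,5E)‑3,5‑dimethyl‑7‑phenylhepta‑2,5‑dien‑1‑ol
Conditions: 12 (1.5 equiv), Red‑Al, THF, 0 °C → rt; EtOAc (destroys excess hydride); then CuI (20 mol %), 11 (1.0 equiv), −20 °C → rt; Rochelle salt
Reagents that add atoms: none
Why: Hydroxyl‑directed trans‑hydroalumination puts Al on C3 cis to the CH2O group (five‑membered oxa‑aluminacycle), and Cu‑mediated SN2 allylation of this alkenylalanate with retention places the new CH2 cis to C1, setting the 6′Z alkene (one‑pot trans‑hydroalumination/alkylation of a propargylic alcohol).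

**Step 8**
Reactants: 13 (2Z,5E)‑3,5‑dimethyl‑7‑phenylhepta‑2,5‑dien‑1‑ol
Product: 14 (2Z,5E)‑1‑bromo‑3,5‑dimethyl‑7‑phenylhepta‑2,5‑diene
Conditions: CBr4, PPh3, CH2Cl2, −30 → 0 °C; used directly
Reagents that add atoms: carbon tetrabromide, BrC(Br)(Br)Br
Why: Low‑temperature Appel bromination (as for nerol → neryl bromide) is a neutral SN2 process that avoids allyl cation formation, so the Z alkene and the skipped diene are preserved.

**Step 9**
Reactants: 14 (2Z,5E)‑1‑bromo‑3,5‑dimethyl‑7‑phenylhepta‑2,5‑diene; 15 trimethyl(prop‑1‑yn‑1‑yl)silane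
Product: 16 [(5Z,8E)‑6,8‑dimethyl‑10‑phenyldeca‑5,8‑dien‑1‑yn‑1‑yl]trimethylsilane
Conditions: 15, n‑BuLi, THF, −78 → −20 °C; then 14, −78 → 0 °C
Reagents that add atoms: none
Why: SN2 alkylation of 3‑lithio‑1‑(trimethylsilyl)propyne at the primary allylic bromide (the γ‑carbon is fully substituted, so SN2′ is blocked) gives the 1,5‑enyne with geometry retained.

**Step 10**
Reactants: 16 [(5Z,8E)‑6,8‑dimethyl‑10‑phenyldeca‑5,8‑dien‑1‑yn‑1‑yl]trimethylsilane
Product: 17 (5Z,8E)‑6,8‑dimethyl‑10‑phenyldeca‑5,8‑dien‑1‑yne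
Conditions: K2CO3, MeOH, rt
Reagents that add atoms: none
Why: Methoxide‑mediated protodesilylation of the alkynylsilane; the skipped diene is inert to K2CO3/MeOH.

**Step 11**
Reactants: 17 (5Z,8E)‑6,8‑dimethyl‑10‑phenyldeca‑5,8‑dien‑1‑yne
Product: 18 (1E,5Z,8E)‑1‑iodo‑2,6,8‑trimethyl‑10‑phenyldeca‑1,5,8‑triene
Conditions: AlMe3 (2.5 equiv), Cp2ZrCl2 (0.25 equiv), CH2Cl2, 0 °C → rt; then I2, THF, −30 → 0 °C
Reagents that add atoms: trimethylaluminium, C[Al](C)C; iodine, II
Why: Negishi Zr‑catalysed carboalumination adds Me–Al syn across the terminal alkyne (Me to the internal carbon) and iodinolysis proceeds with retention, setting the 2′E alkene; trisubstituted alkenes do not react.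

**Step 12**
Reactants: 6 4‑hydroxy‑3‑methoxy‑5,6‑dimethyl‑2H‑pyran‑2‑one; 18 (1E,5Z,8E)‑1‑iodo‑2,6,8‑trimethyl‑10‑phenyldeca‑1,5,8‑triene
Product: 19 lehualide A, 4‑hydroxy‑3‑methoxy‑5‑methyl‑6‑[(2E,6Z,9E)‑3,7,9‑trimethyl‑11‑phenylundeca‑2,6,9‑trien‑1‑yl]‑2H‑pyran‑2‑one
Conditions: 6 (1.5 equiv), LDA (3.1 equiv), THF–DMPU, −78 → −30 °C; ZnCl2 (3.2 equiv), → 0 °C; then 18 (1.0 equiv), Pd(OAc)2 (4 mol %), SPhos (8 mol %), 25–40 °C; aq. citric acid
Reagents that add atoms: none
Why: Proposed new method: Pd‑catalysed vinylogous sp3–sp2 cross‑coupling of an unprotected 4‑hydroxy‑6‑methyl‑2‑pyranone through its O,C‑dianion — double deprotonation gives the dianion whose carbanionic site is the 6‑CH2 (the 6‑methyl is vinylogous to the lactone carbonyl, the 5‑methyl is not), ZnCl2 turns it into a weakly basic heterobenzylic zinc reagent that should not deprotonate the doubly activated C1′H2 of the product, 18 adds oxidatively to Pd(0) with retention of E geometry, and transmetalation followed by C(sp3)–C(sp2) reductive elimination at the unhindered CH2 terminus (no β‑hydrogen, pyronate aromaticity kept) gives 19 as its zinc pyronate; the closest known reactions are Negishi coupling of benzylic zinc reagents with alkenyl halides, Pd‑catalysed α‑alkenylation/γ‑arylation of zinc (di)enolates, and the classical sp3 alkylation of 4‑hydroxy‑6‑methyl‑2‑pyranone dianions.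

**Compound list**
1 | methyl methoxyacetate | COCC(=O)OC | starting material
2 | propionyl chloride | CCC(=O)Cl | starting material
3 | methyl 2‑methoxy‑3‑oxopentanoate (racemic) | CCC(=O)C(OC)C(=O)OC | intermediate
4 | N‑methoxy‑N‑methylacetamide | CC(=O)N(C)OC | starting material
5 | methyl 2‑methoxy‑4‑methyl‑3,5‑dioxohexanoate (stereoisomer mixture) | CC(=O)C(C)C(=O)C(OC)C(=O)OC | intermediate
6 | 4‑hydroxy‑3‑methoxy‑5,6‑dimethyl‑2H‑pyran‑2‑one | COc1c(O)c(C)c(C)oc1=O | intermediate
7 | phenylacetaldehyde | O=CCc1ccccc1 | starting material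
8 | ethyl 2‑(triphenylphosphoranylidene)propanoate | CCOC(=O)C(C)=P(c1ccccc1)(c1ccccc1)c1ccccc1 | starting material
9 | ethyl (2E)‑2‑methyl‑4‑phenylbut‑2‑enoate | CCOC(=O)/C(C)=C/Cc1ccccc1 | intermediate
10 | (2E)‑2‑methyl‑4‑phenylbut‑2‑en‑1‑ol | OC/C(C)=C/Cc1ccccc1 | intermediate
11 | [(2E)‑4‑bromo‑3‑methylbut‑2‑en‑1‑yl]benzene | BrC/C(C)=C/Cc1ccccc1 | intermediate
12 | but‑2‑yn‑1‑ol | CC#CCO | starting material
13 | (2Z,5E)‑3,5‑dimethyl‑7‑phenylhepta‑2,5‑dien‑1‑ol | OC/C=C(/C)C/C(C)=C/Cc1ccccc1 | intermediate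
14 | (2Z,5E)‑1‑bromo‑3,5‑dimethyl‑7‑phenylhepta‑2,5‑diene | BrC/C=C(/C)C/C(C)=C/Cc1ccccc1 | intermediate
15 | trimethyl(prop‑1‑yn‑1‑yl)silane | CC#C[Si](C)(C)C | starting material
16 | [(5Z,8E)‑6,8‑dimethyl‑10‑phenyldeca‑5,8‑dien‑1‑yn‑1‑yl]trimethylsilane | C[Si](C)(C)C#CCC/C=C(/C)C/C(C)=C/Cc1ccccc1 | intermediate
17 | (5Z,8E)‑6,8‑dimethyl‑10‑phenyldeca‑5,8‑dien‑1‑yne | C#CCC/C=C(/C)C/C(C)=C/Cc1ccccc1 | intermediate
18 | (1E,5Z,8E)‑1‑iodo‑2,6,8‑trimethyl‑10‑phenyldeca‑1,5,8‑triene | I/C=C(\C)CC/C=C(/C)C/C(C)=C/Cc1ccccc1 | intermediate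
19 | lehualide A | COc1c(O)c(C)c(C/C=C(\C)CC/C=C(/C)C/C(C)=C/Cc2ccccc2)oc1=O | target

**Totals**
Total steps: 12. Longest linear sequence: 9 (Steps 4–12, from phenylacetaldehyde); the pyranone branch is 3 steps.

**Three steps most likely to fail, with fallbacks**
- **Step 12 (proposed new coupling).** Risks: coupling at C5 or oxygen, product deprotonation and alkene migration into conjugation, or simple protonolysis. Fallback (known chemistry, reversed polarity):
  - Make the electrophilic pyranone: use N‑methoxy‑N‑methyl‑2‑(benzyloxy)acetamide in Step 2, DBU cyclisation, 4‑O‑pivaloylation, H2/Pd–C debenzylation, then CBr4/PPh3 to give the 6‑(bromomethyl)pyranone.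
  - Convert 18 to the alkenylzinc (t‑BuLi, ZnCl2) or alkenylstannane and couple under Pd(0) (Negishi/Stille of a benzylic‑type bromide).
  - Remove the pivalate with K2CO3/MeOH.
- **Step 7 (one‑pot hydroalumination/Cu allylation).** Risks: SN2′ attack on 11 giving the branched isomer, or low conversion of the alanate. Fallback: quench the alanate with I2 to isolate (Z)‑3‑iodobut‑2‑en‑1‑ol, protect as the TBS ether, convert to the alkenylzinc (t‑BuLi, ZnCl2) and run a Pd(PPh3)4‑catalysed alkenyl–allyl Negishi coupling with 11 (π‑allyl pathway, bond formation at the unhindered CH2 terminus), then TBAF.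
- **Step 2 (dianion acylation).** Risks: O‑acylation, proton transfer or low yield with the α‑methoxy dianion. Fallback (different disconnection, methoxy installed last): acylate the dianion of 3‑methylpentane‑2,4‑dione with methyl chloroformate to give methyl 4‑methyl‑3,5‑dioxohexanoate, do diazo transfer at C2 (p‑ABSA, Et3N), Rh2(OAc)4‑catalysed O–H insertion into MeOH to give 5, then the Step 3 cyclisation.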